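Read the substrate curve of the south run, which is this very flask followed so far, before its target curve.

- south: substrate 0.10 M; reagent 0.080 M; free catalyst 15 mM; the very flask that is asked about, followed so far
- flask: substrate 0.10 M; reagent 0.0800 M; free catalyst 15 mM; time 2.0 d

south run (percent of the substrate charged)

| time / h | target / % | substrate / % |
|---|---|---|
| 1.50 | 35 | 37 |
| 4.00 | 54 | 12 |
| 8.00 | 60 | 7 |
| 12.0 | 62 | 2 |
| 20.0 | 64 | 5 |
| 25.0 | 64 | 5 |
| 30.0 | 62 | 5 |

(readings scatter by 2 percentage points)

- maple: at 2.0 d add free catalyst, 100% of the amount charged, then wait 4.0 d
- oak: at 2.0 d take out 90% of the target then present, then wait 4.0 d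
- elm: change nothing and wait 4.0 d more
- larch: at 2.0 d add reagent, 100% of the amount charged, then wait 4.0 d

- target that was removed still counts
- additions bring no volume worth counting

- target, in percent of the substrate first charged, at 2.0 d
- which option adds most target ("none" when 2 percentage points or less is all one gets) (maple / oak / elm / larch / none)
- target present, with what was taken out counted in, in percent of the substrate first charged, after oak
- target present, with what was taken out counted in, in percent of the substrate first charged, after elm

What does a stall with substrate still present suggest? The readings from 20.0 h on average S∞ = 5.00%. My model has substrate loss pseudo-first-order, with a rate constant proportional to free catalyst, and free catalyst decaying first-order. Then L = ln(substrate charged/substrate) climbs to a ceiling L∞ = kτ, where k is the initial rate constant and τ the mean lifetime of free catalyst. Here L∞ = 3.00.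

A first value of τ? Taking the 1.50 h reading as the initial slope gives k = 0.663 h⁻¹, so τ = 4.52 h.

But catalyst was already dying in that interval? Yes, so I put the answer back. That τ makes the mean free catalyst over the interval 85.1% of its charge, which raises k to 0.779 h⁻¹ and lowers τ to 3.85 h. This τ is the working life of the catalyst, the mean time free catalyst survives.

Is there a test? The 8.00 h reading went unused: the curve gives 7.27% substrate, and the reading is 7%.

Might the reagent be out instead? The readings do not show reagent. Target levels at 63.3%, leaving a gap of 31.7% of the substrate charged. If that gap is a held-up form containing no reagent, the spare reagent is 16.7% on the same scale. This is my weakest step.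

Your commitment? At 2.0 d the flask is 12.5 working lives old, so I expect target near 63.3% at that time and no gain from elm, oak or larch. Maple brings fresh catalyst, so it is my pick, with an expected gain of up to 16.7%.

The forecast gives 63% now, 63% after oak and 63% after elm, but names larch as best, holding that “the reagent is spent”, and there it parts from my reckoning.

The flask gives 64.0% at 2.0 d, 64.0% after oak and 64.0% after elm; the best option is maple, adding 12 percentage points, against 0 points for larch.

    substrate + free catalyst → free catalyst + intermediate (k = 0.938 L mol⁻¹ min⁻¹)
    reagent + free catalyst + intermediate → free catalyst + target (k = 16.0 L² mol⁻² min⁻¹)
    free catalyst → spent catalyst (k = 0.00467 min⁻¹)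

Carry k and τ unchanged to the neighbour flask charged with 0.20 M of reagent, or 2.00 equiv, all else as in the recipe. The reckoning exp(−kτ) gives a substrate end of 4.98%, and the neighbour flask ends at 4.92%, the flask itself at 4.92%. At 48.0 h the neighbour flask is 12.5 working lives old and holds 0% free catalyst, as the flask itself holds 0%. Its intermediate stands at 4.53%, against 31.1% in the flask, and its target at 90.6%.

The runs are calculated with constants of no real substance, noise included.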